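**Strategy.** Ring C is disconnected so that C4 is a carbon monoxide unit inserted between C4a of ring A and C3, while O1–C2 arises from addition of a ring A phenol oxygen to the ring B aryl alkyne. The feature exploited is the symmetry of ring A: with O5 silylated, the 2-methoxyphloroglucinol core lacking C4 has a mirror plane through C8 and C5, so its two C–H positions are equivalent and iodination at either one fixes methoxy at C8. One palladium-catalysed operation then unites the iodoarene diacetate, CO and the prenyloxy alkyne, forming C4a–C4, C4–C3 and O1–C2 and closing ring C; only the acetoxy oxygen next to iodine can cyclise.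

Key step: step 7

Remark: the target has no stereocentre, so configuration has to be controlled nowhere; prenyl means 3-methylbut-2-en-1-yl and TIPS means triisopropylsilyl.

**Route**

Step 1
Reactants: 1 2-methoxyresorcinol
Product: 2 2-methoxy-1,3-phenylene diacetate
Conditions: Ac2O (2.5 equiv), pyridine, DMAP (cat.), CH2Cl2, 0 °C to rt
Reagents that add atoms: acetic anhydride, CC(=O)OC(C)=O
Why: Nucleophile-catalysed O-acylation of both phenols should be clean and gives a symmetric ring without acidic O–H for the borylation.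

Step 2
Reactants: 2 2-methoxy-1,3-phenylene diacetate
Product: 4 5-hydroxy-2-methoxy-1,3-phenylene diacetate, via pinacol boronate 3 (not isolated)
Conditions: [Ir(OMe)(cod)]2 (1.5 mol%), 4,4'-di-tert-butyl-2,2'-bipyridine (3 mol%), B2pin2 (1.0 equiv), THF, 80 °C; then acetone, aqueous KHSO5 (as Oxone, 2KHSO5·KHSO4·K2SO4), rt, 10 min
Reagents that add atoms: bis(pinacolato)diboron, CC1(C)OB(OC1(C)C)B1OC(C)(C)C(C)(C)O1 (its boryl group stays only in intermediate 3); potassium peroxymonosulfate, [K+].[O-]S(=O)(=O)OO (the new hydroxyl oxygen)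
Why: Iridium-catalysed aromatic C–H borylation is governed by sterics and should select C5, the only C–H without an ortho substituent, and peroxymonosulfate then oxidises the aryl boronate to the phenol (1,2-aryl shift from boron to oxygen) under near-neutral conditions that should spare the aryl acetates.

Step 3
Reactants: 4 5-hydroxy-2-methoxy-1,3-phenylene diacetate
Product: 5 2-methoxy-5-(triisopropylsilyloxy)-1,3-phenylene diacetate
Conditions: TIPSOTf (1.2 equiv), 2,6-lutidine, CH2Cl2, 0 °C
Reagents that add atoms: triisopropylsilyl trifluoromethanesulfonate, CC(C)[Si](OS(=O)(=O)C(F)(F)F)(C(C)C)C(C)C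
Why: O-Silylation of the single free phenol with a silyl triflate and a non-nucleophilic base should be fast and avoids acyl transfer from the aryl acetates, installing an amine-stable cap on the future O5.

Step 4
Reactants: 5 2-methoxy-5-(triisopropylsilyloxy)-1,3-phenylene diacetate
Product: 6 4-iodo-2-methoxy-5-(triisopropylsilyloxy)-1,3-phenylene diacetate
Conditions: N-iodosuccinimide (1.05 equiv), CF3CO2H (0.3 equiv), MeCN, 0 °C to rt, dark
Reagents that add atoms: N-iodosuccinimide, O=C1CCC(=O)N1I
Why: Electrophilic aromatic iodination should take place at C4, which is ortho to the silyloxy group and ortho/para to the two acetoxy groups; C4 and C6 are related by the mirror plane, so a single mono-iodide can form, and the first iodine slows a second substitution.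

Step 5
Reactants: 7 4-hydroxybenzaldehyde; 8 prenyl bromide
Product: 9 4-[(3-methylbut-2-en-1-yl)oxy]benzaldehyde
Conditions: K2CO3, acetone, 55 °C
Reagents that add atoms: none
Why: Williamson etherification (SN2 of the phenoxide at the primary allylic bromide) should give the aryl prenyl ether.

Step 6
Reactants: 9 4-[(3-methylbut-2-en-1-yl)oxy]benzaldehyde
Product: 10 1-ethynyl-4-[(3-methylbut-2-en-1-yl)oxy]benzene
Conditions: dimethyl (1-diazo-2-oxopropyl)phosphonate (1.3 equiv), K2CO3, MeOH, rt
Reagents that add atoms: dimethyl (1-diazo-2-oxopropyl)phosphonate, COP(=O)(OC)C(=[N+]=[N-])C(C)=O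
Why: Seyferth–Gilbert homologation with the Ohira–Bestmann reagent (olefination to the diazoalkene, loss of N2, 1,2-hydride shift of the alkylidene carbene) should convert the aldehyde into the terminal alkyne under carbonate/methanol conditions that leave the prenyl ether alone.

Step 7
Reactants: 6 4-iodo-2-methoxy-5-(triisopropylsilyloxy)-1,3-phenylene diacetate; 10 1-ethynyl-4-[(3-methylbut-2-en-1-yl)oxy]benzene; 11 carbon monoxide
Product: 14 7-hydroxy-8-methoxy-2-[4-(prenyloxy)phenyl]-5-(triisopropylsilyloxy)-4H-chromen-4-one, via ynone diacetate 12 (not isolated), via diethylamino enone 13 (not isolated)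
Conditions: PdCl2(PPh3)2 (5 mol%), 1,3-bis(diphenylphosphino)propane (5 mol%), thiourea (5 mol%), CO (1 atm, balloon), Et2NH (solvent), DBU (2 equiv), 10 (1.5 equiv), 40 °C
Reagents that add atoms: diethylamine, CCNCC (its atoms stay only in intermediate 13 and leave again on ring closure)
Why: Zerovalent palladium generated from PdCl2(PPh3)2 adds oxidatively to the C–I bond of 6, CO inserts to give an aroylpalladium iodide, and the alkynyl group of 10 is transferred with amine base so that reductive elimination gives ynone 12 with C4a–C4 and C4–C3 in place. Diethylamine then adds to the ynone and removes both acetyl groups as the amide, giving enaminone 13 (drawn E, as expected for a secondary amine), whose phenoxide on the future C8a attacks the amino-bearing carbon and expels diethylamine, forming O1–C2. The closest known reaction type is the palladium-catalysed carbonylative annulation of ortho-iodophenols or ortho-iodophenyl acetates with terminal alkynes to flavones. Ring C closes in the 6-endo-trig mode by addition–elimination at the β-carbon of the enaminone, and no stereocentre is formed. The step needs carbonylative instead of direct alkynylation (copper-free conditions under CO), 6-endo instead of 5-exo closure (the secondary amine turns the ynone into an enaminone that can only be attacked at C2), and cyclisation through the oxygen that becomes O1 and not through O5 (O5 is held as an amine-stable triisopropylsilyl ether, which fixes methoxy at C8).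

Step 8
Reactants: 14 7-hydroxy-8-methoxy-2-[4-(prenyloxy)phenyl]-5-(triisopropylsilyloxy)-4H-chromen-4-one
Product: 15 8-methoxy-2-[4-(prenyloxy)phenyl]-5,7-bis(triisopropylsilyloxy)-4H-chromen-4-one
Conditions: TIPSCl (1.3 equiv), imidazole, DMF, rt
Reagents that add atoms: triisopropylsilyl chloride, CC(C)[Si](Cl)(C(C)C)C(C)C
Why: Imidazole-mediated O-silylation of the acidic 7-hydroxyl should be easy; it removes the only acidic proton before the lithiation and blocks O7 against the later prenylation.

Step 9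
Reactants: 15 8-methoxy-2-[4-(prenyloxy)phenyl]-5,7-bis(triisopropylsilyloxy)-4H-chromen-4-one
Product: 18 3-hydroxy-8-methoxy-2-[4-(prenyloxy)phenyl]-5,7-bis(triisopropylsilyloxy)-4H-chromen-4-one, via 3-lithioflavone 16 (not isolated), via dimethyl boronate 17 (not isolated)
Conditions: lithium diisopropylamide (1.5 equiv), THF, −78 °C; B(OMe)3 (3 equiv), −78 to 0 °C; AcOH (1.5 equiv), 30% aqueous H2O2, 0 °C; aqueous Na2S2O3 quench
Reagents that add atoms: lithium diisopropylamide, [Li+].CC(C)[N-]C(C)C (lithium of intermediate 16 only); trimethyl borate, COB(OC)OC (boryl group of intermediate 17 only); hydrogen peroxide, OO (the new hydroxyl oxygen)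
Why: Deprotonation of the flavone C3–H by the hindered amide base at −78 °C (vinyl lithiation assisted by the C4 carbonyl oxygen), borylation and oxidation of the C–B bond with hydrogen peroxide (1,2-shift from boron to oxygen) is an established flavone-to-flavonol sequence, and the non-nucleophilic base and the peracid-free oxidant should spare the silyl and prenyl ethers.

Step 10
Reactants: 18 3-hydroxy-8-methoxy-2-[4-(prenyloxy)phenyl]-5,7-bis(triisopropylsilyloxy)-4H-chromen-4-one; 8 prenyl bromide
Product: 19 8-methoxy-3-(prenyloxy)-2-[4-(prenyloxy)phenyl]-5,7-bis(triisopropylsilyloxy)-4H-chromen-4-one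
Conditions: K2CO3 (anhydrous), acetone, 45 °C
Reagents that add atoms: none
Why: Williamson O-alkylation of the 3-hydroxyl, the only free hydroxyl, should give the 3-prenyl ether while both phenolic oxygens stay masked as bulky silyl ethers.

Step 11
Reactants: 19 8-methoxy-3-(prenyloxy)-2-[4-(prenyloxy)phenyl]-5,7-bis(triisopropylsilyloxy)-4H-chromen-4-one
Product: 20 5,7-dihydroxy-8-methoxy-3-(prenyloxy)-2-[4-(prenyloxy)phenyl]-4H-chromen-4-one (the target)
Conditions: Bu4NF (2.5 equiv), AcOH (2.5 equiv), THF, 0 °C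
Reagents that add atoms: none
Why: Fluoride-induced cleavage of both aryl silyl ethers (attack at silicon, Si–F bond formation), buffered with acetic acid, should release the 5- and 7-hydroxyls without touching the allylic ethers, the methyl ether or the chromone.

**Compound list**

1 | 2-methoxyresorcinol | COc1c(O)cccc1O | starting material
2 | 2-methoxy-1,3-phenylene diacetate | COc1c(OC(C)=O)cccc1OC(C)=O | intermediate
3 | 2-methoxy-5-(4,4,5,5-tetramethyl-1,3,2-dioxaborolan-2-yl)-1,3-phenylene diacetate | COc1c(OC(C)=O)cc(B2OC(C)(C)C(C)(C)O2)cc1OC(C)=O | intermediate (not isolated)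
4 | 5-hydroxy-2-methoxy-1,3-phenylene diacetate | COc1c(OC(C)=O)cc(O)cc1OC(C)=O | intermediate
5 | 2-methoxy-5-(triisopropylsilyloxy)-1,3-phenylene diacetate | COc1c(OC(C)=O)cc(O[Si](C(C)C)(C(C)C)C(C)C)cc1OC(C)=O | intermediate
6 | 4-iodo-2-methoxy-5-(triisopropylsilyloxy)-1,3-phenylene diacetate | CC(=O)Oc1cc(O[Si](C(C)C)(C(C)C)C(C)C)c(I)c(OC(C)=O)c1OC | intermediate
7 | 4-hydroxybenzaldehyde | O=Cc1ccc(O)cc1 | starting material
8 | prenyl bromide (1-bromo-3-methylbut-2-ene) | CC(C)=CCBr | starting material
9 | 4-[(3-methylbut-2-en-1-yl)oxy]benzaldehyde | O=Cc1ccc(OCC=C(C)C)cc1 | intermediate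
10 | 1-ethynyl-4-[(3-methylbut-2-en-1-yl)oxy]benzene | C#Cc1ccc(OCC=C(C)C)cc1 | intermediate
11 | carbon monoxide | [C-]#[O+] | starting material
12 | 2-methoxy-4-{3-[4-(prenyloxy)phenyl]prop-2-ynoyl}-5-(triisopropylsilyloxy)-1,3-phenylene diacetate | CC(=O)Oc1cc(O[Si](C(C)C)(C(C)C)C(C)C)c(C(=O)C#Cc2ccc(OCC=C(C)C)cc2)c(OC(C)=O)c1OC | intermediate (not isolated)
13 | (E)-3-(diethylamino)-1-[2,4-dihydroxy-3-methoxy-6-(triisopropylsilyloxy)phenyl]-3-[4-(prenyloxy)phenyl]prop-2-en-1-one | COc1c(O)cc(O[Si](C(C)C)(C(C)C)C(C)C)c(C(=O)/C=C(/N(CC)CC)c2ccc(OCC=C(C)C)cc2)c1O | intermediate (not isolated)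
14 | 7-hydroxy-8-methoxy-2-[4-(prenyloxy)phenyl]-5-(triisopropylsilyloxy)-4H-chromen-4-one | COc1c(O)cc(O[Si](C(C)C)(C(C)C)C(C)C)c2c(=O)cc(-c3ccc(OCC=C(C)C)cc3)oc12 | intermediate
15 | 8-methoxy-2-[4-(prenyloxy)phenyl]-5,7-bis(triisopropylsilyloxy)-4H-chromen-4-one | COc1c(O[Si](C(C)C)(C(C)C)C(C)C)cc(O[Si](C(C)C)(C(C)C)C(C)C)c2c(=O)cc(-c3ccc(OCC=C(C)C)cc3)oc12 | intermediate
16 | 3-lithio-8-methoxy-2-[4-(prenyloxy)phenyl]-5,7-bis(triisopropylsilyloxy)-4H-chromen-4-one | COc1c(O[Si](C(C)C)(C(C)C)C(C)C)cc(O[Si](C(C)C)(C(C)C)C(C)C)c2c(=O)c([Li])c(-c3ccc(OCC=C(C)C)cc3)oc12 | intermediate (not isolated)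
17 | dimethyl {8-methoxy-4-oxo-2-[4-(prenyloxy)phenyl]-5,7-bis(triisopropylsilyloxy)-4H-chromen-3-yl}boronate | COc1c(O[Si](C(C)C)(C(C)C)C(C)C)cc(O[Si](C(C)C)(C(C)C)C(C)C)c2c(=O)c(B(OC)OC)c(-c3ccc(OCC=C(C)C)cc3)oc12 | intermediate (not isolated)
18 | 3-hydroxy-8-methoxy-2-[4-(prenyloxy)phenyl]-5,7-bis(triisopropylsilyloxy)-4H-chromen-4-one | COc1c(O[Si](C(C)C)(C(C)C)C(C)C)cc(O[Si](C(C)C)(C(C)C)C(C)C)c2c(=O)c(O)c(-c3ccc(OCC=C(C)C)cc3)oc12 | intermediate
19 | 8-methoxy-3-(prenyloxy)-2-[4-(prenyloxy)phenyl]-5,7-bis(triisopropylsilyloxy)-4H-chromen-4-one | COc1c(O[Si](C(C)C)(C(C)C)C(C)C)cc(O[Si](C(C)C)(C(C)C)C(C)C)c2c(=O)c(OCC=C(C)C)c(-c3ccc(OCC=C(C)C)cc3)oc12 | intermediate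
20 | 5,7-dihydroxy-8-methoxy-3,4'-diprenyloxyflavone | COc1c(O)cc(O)c2c(=O)c(OCC=C(C)C)c(-c3ccc(OCC=C(C)C)cc3)oc12 | target

**Step count**

Total steps: 11. Longest linear sequence: 9 steps (steps 1–4 and 7–11); the alkyne branch (steps 5 and 6) joins at step 7.

**Steps most likely to fail**

1. Step 7. Several processes can divert the coupling:
- CO insertion at the doubly ortho-substituted aryl–palladium bond may lag behind direct alkynylation.
- The aroylpalladium may be captured by diethylamine.
- Zerovalent palladium with a secondary amine may ionise the prenyl ether.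
- Ring closure may leak to the 5-exo mode.

The fallback builds the ynone without palladium or CO; it sets out from 5 and comes back at 15, so step 8 is skipped. Methanolysis of both acetates (K2CO3, MeOH, 0 °C) should give 2-methoxy-5-(triisopropylsilyloxy)benzene-1,3-diol F1. Vilsmeier–Haack formylation (POCl3, DMF, MeCN, 0 °C, then aqueous NaOAc) at either of the two equivalent positions should give 2,4-dihydroxy-3-methoxy-6-(triisopropylsilyloxy)benzaldehyde F2. The hydroxyl para to the formyl group is not chelated to it and should be silylated selectively (TIPSCl, imidazole, CH2Cl2, 0 °C) to give 2-hydroxy-3-methoxy-4,6-bis(triisopropylsilyloxy)benzaldehyde F3. Addition of the lithium acetylide of 10 (n-BuLi, THF, −78 °C, 2.5 equiv, the first equivalent being consumed by the phenol) should give racemic 2-{1-hydroxy-3-[4-(prenyloxy)phenyl]prop-2-yn-1-yl}-6-methoxy-3,5-bis(triisopropylsilyloxy)phenol F4. Oxidation with MnO2 in CH2Cl2 should give 1-[2-hydroxy-3-methoxy-4,6-bis(triisopropylsilyloxy)phenyl]-3-[4-(prenyloxy)phenyl]prop-2-yn-1-one F5. Diethylamine in ethanol at rt should then close ring C in the 6-endo mode through the only free ortho oxygen to give 15.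

2. Step 9. Several processes can divert the hydroxylation:
- The 3-lithio species may open ring C by β-elimination of the O1 phenoxide on warming.
- The base may deprotonate the prenyl ether methylene or a ring position instead.
- The boronate may protodeboronate.
- The oxidant may attack the prenyl alkenes.

The fallback replaces C3 metalation by electrophilic epoxidation of C2=C3, done before any prenyl alkene is present; it sets out from 6 and comes back at 19. The annulation of step 7 is run with purchased 1-(benzyloxy)-4-ethynylbenzene (C#Cc1ccc(OCc2ccccc2)cc1) in place of 10 and should give 2-[4-(benzyloxy)phenyl]-7-hydroxy-8-methoxy-5-(triisopropylsilyloxy)-4H-chromen-4-one F6. Silylation as in step 8 should give 2-[4-(benzyloxy)phenyl]-8-methoxy-5,7-bis(triisopropylsilyloxy)-4H-chromen-4-one F7. Dimethyldioxirane (acetone/CH2Cl2, 0 °C) should give the racemic, necessarily cis-fused 2-[4-(benzyloxy)phenyl]-2,3-epoxy-8-methoxy-5,7-bis(triisopropylsilyloxy)chroman-4-one F8, which is not isolated. Catalytic p-toluenesulfonic acid should open it to 2-[4-(benzyloxy)phenyl]-3-hydroxy-8-methoxy-5,7-bis(triisopropylsilyloxy)-4H-chromen-4-one F9. Hydrogenolysis (H2, Pd/C, EtOAc, rt) should give 3-hydroxy-2-(4-hydroxyphenyl)-8-methoxy-5,7-bis(triisopropylsilyloxy)-4H-chromen-4-one F10. Double Williamson alkylation with 8 (2.4 equiv, K2CO3, acetone, 45 °C) should give 19.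

3. Step 4. Substitution next to the bulky silyl ether may be sluggish, the acid may slowly cleave the silyl ether, or a second iodination may occur under forcing. The fallback inverts silylation and iodination so that the halogenation runs on the strongly activated, unhindered free phenol; it sets out from 4 and comes back at 6. N-Iodosuccinimide (1.0 equiv, CH2Cl2, −20 to 0 °C) should iodinate ortho to the hydroxyl and give 5-hydroxy-4-iodo-2-methoxy-1,3-phenylene diacetate F11, and TIPSOTf with 2,6-lutidine (CH2Cl2, 0 °C) should then give 6.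

**Further compounds**

F1 | step 7 | 2-methoxy-5-(triisopropylsilyloxy)benzene-1,3-diol | COc1c(O)cc(O[Si](C(C)C)(C(C)C)C(C)C)cc1O
F2 | step 7 | 2,4-dihydroxy-3-methoxy-6-(triisopropylsilyloxy)benzaldehyde | COc1c(O)cc(O[Si](C(C)C)(C(C)C)C(C)C)c(C=O)c1O
F3 | step 7 | 2-hydroxy-3-methoxy-4,6-bis(triisopropylsilyloxy)benzaldehyde | COc1c(O[Si](C(C)C)(C(C)C)C(C)C)cc(O[Si](C(C)C)(C(C)C)C(C)C)c(C=O)c1O
F4 | step 7 | 2-{1-hydroxy-3-[4-(prenyloxy)phenyl]prop-2-yn-1-yl}-6-methoxy-3,5-bis(triisopropylsilyloxy)phenol (racemic) | COc1c(O[Si](C(C)C)(C(C)C)C(C)C)cc(O[Si](C(C)C)(C(C)C)C(C)C)c(C(O)C#Cc2ccc(OCC=C(C)C)cc2)c1O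
F5 | step 7 | 1-[2-hydroxy-3-methoxy-4,6-bis(triisopropylsilyloxy)phenyl]-3-[4-(prenyloxy)phenyl]prop-2-yn-1-one | COc1c(O[Si](C(C)C)(C(C)C)C(C)C)cc(O[Si](C(C)C)(C(C)C)C(C)C)c(C(=O)C#Cc2ccc(OCC=C(C)C)cc2)c1O
F6 | step 9 | 2-[4-(benzyloxy)phenyl]-7-hydroxy-8-methoxy-5-(triisopropylsilyloxy)-4H-chromen-4-one | COc1c(O)cc(O[Si](C(C)C)(C(C)C)C(C)C)c2c(=O)cc(-c3ccc(OCc4ccccc4)cc3)oc12
F7 | step 9 | 2-[4-(benzyloxy)phenyl]-8-methoxy-5,7-bis(triisopropylsilyloxy)-4H-chromen-4-one | COc1c(O[Si](C(C)C)(C(C)C)C(C)C)cc(O[Si](C(C)C)(C(C)C)C(C)C)c2c(=O)cc(-c3ccc(OCc4ccccc4)cc3)oc12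
F8 | step 9 | 2-[4-(benzyloxy)phenyl]-2,3-epoxy-8-methoxy-5,7-bis(triisopropylsilyloxy)chroman-4-one (racemic, cis-fused, not isolated) | COc1c(O[Si](C(C)C)(C(C)C)C(C)C)cc(O[Si](C(C)C)(C(C)C)C(C)C)c2c1OC1(c3ccc(OCc4ccccc4)cc3)OC1C2=O
F9 | step 9 | 2-[4-(benzyloxy)phenyl]-3-hydroxy-8-methoxy-5,7-bis(triisopropylsilyloxy)-4H-chromen-4-one | COc1c(O[Si](C(C)C)(C(C)C)C(C)C)cc(O[Si](C(C)C)(C(C)C)C(C)C)c2c(=O)c(O)c(-c3ccc(OCc4ccccc4)cc3)oc12
F10 | step 9 | 3-hydroxy-2-(4-hydroxyphenyl)-8-methoxy-5,7-bis(triisopropylsilyloxy)-4H-chromen-4-one | COc1c(O[Si](C(C)C)(C(C)C)C(C)C)cc(O[Si](C(C)C)(C(C)C)C(C)C)c2c(=O)c(O)c(-c3ccc(O)cc3)oc12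
F11 | step 4 | 5-hydroxy-4-iodo-2-methoxy-1,3-phenylene diacetate | CC(=O)Oc1cc(O)c(I)c(OC(C)=O)c1OC
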